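One equivalent of solid substrate in this flask meets 0.500 equivalents of protic impurity, and the reckoning begins from that ratio.

    solid substrate + protic impurity → quenched substrate (k1 = 17 M⁻¹ min⁻¹)
    solid substrate ⇌ dissolved substrate, rate k2*(cs2 - [dissolved substrate]) while solid is left; crystals form when [dissolved substrate] > cs2 (cs2 = 3.5 mM, k2 = 0.031 min⁻¹)
    crystals ⇌ target, rate k3*(cs3 - [target]) while solid is left; crystals form when [target] > cs3 (cs3 = 0.21 mM, k3 = 9.1 min⁻¹)
    reagent → decomposition product (k4 = 2.9 × 10⁻⁵ min⁻¹)
    dissolved substrate + reagent → target (k5 = 75 M⁻¹ min⁻¹)

solid substrate 20 mM; reagent 1.20 equiv; protic impurity 10.0 mM; time 2.5 h

1. how much target and crystals together there is at 2.5 h, in percent of the solid substrate charged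
2. the change that raises the amount of target and crystals together at 2.5 h, in percent of the solid substrate charged most ("none" if none brings more than 2 percentage points) (autumn / spring / winter / noon / none)
3. amount of target and crystals together at 2.5 h, in percent of the solid substrate charged, after spring

- autumn: doubling the solubility in step 3, all else as stated
- spring: doubling the dissolution coefficient of step 2, all else as stated
- winter: doubling the amount of reagent, all else as stated
- noon: doubling the solubility in step 2, all else as stated

- for target the crystals are counted in
- as a solid, counted per litre of solution: solid substrate, crystals
- at the start none of the solid substrate is in solution
- run time (flask): 2.5 h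

Reckoned by hand, the first question is which step reaches the solid substrate sooner. Dissolution cannot pass 0.109 mM min⁻¹, while at the start the quench runs at 3.40 mM min⁻¹, 31.2 times faster than dissolution. The protic impurity, with a half-life of 2.04 min at the charged solid, therefore takes its own amount of solid substrate mole for mole and spares 50.0% of the charge.

Can dissolution deliver that remainder in time? Into a solution kept empty it can deliver 81.4% by the end of the run, more than the spared share, and the remainder needs 92.2 min of the 150 min.

Does the solution stay nearly empty? Dissolved substrate has a half-life of 0.39 min against reagent, far shorter than those 92.2 min, and the 24.0 mM of reagent exceeds the 10.0 mM of substrate it has to meet. Dissolution is thus the rate-limiting step.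

While the quench outruns dissolution and reagent stays in excess, the lesser of what the impurity spares and what dissolution can deliver in the run, here 50.0%, is the yield ceiling. Spring and noon double the larger share, while autumn and winter enter neither, so the reckoning expects 50.0% after spring and no useful change.

The forecast gave 50%, none as the best change and 50.3% after spring, a little more than the ceiling, holding that faster dissolution “only lets a trace of impurity survive until the solid runs out”.

The simulation gives 50.0% for the flask, 50.4% after spring and none as the best change. Half of the quench turnover in the flask is done by 2.41 min, and the result stands at the ceiling of 50.0%. A neighbour flask charged with 80 mM of solid substrate, its protic impurity still at 10.0 mM, has a ceiling of 20.3%, with delivery now the lesser share. That neighbour gives 20.2% and ends with 67.3% of its charge still solid.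

The constants used here belong to no real substance; no experiment stands behind them.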